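Assumption: onocerane locants are used throughout (left decalin C1–C10 with C26 on C8, bridge C11–C12, right decalin C13–C22 with C27 on C14; right-half intermediates keep C13–C22), α/β refer to each decalin drawn with its angular methyl β, and the (R,SP) hand of the ferrocenyl bisphosphine is taken to direct the alkyl group to the Re face of C9; if the sense of induction is the opposite one, the (S,RP) ligand is used in the same step.

No error was found in the structures of the key step (precursors, product, the (S) configuration of the bicyclic starting diketone). Two points of design were changed. The enolate is trapped without BF3·OEt2, because the acyclic C8 ketal would ionise. The ring B pattern of the right half is reached through a ketone that can enolise in one direction only.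

## Structural features

The target, 3β-hydroxyonocera-8(26),14-dien-21-one, consists of two trans-fused decalins that are joined only by the ethano bridge C11–C12 between C9 and C13. The left decalin has ring A (C1–C5, C10) with the 3β-hydroxyl next to the gem-dimethyl carbon C4, and ring B (C5–C10) with the exocyclic methylene C8=C26. The right decalin has ring B (C13–C18) with the trisubstituted C14=C15 alkene carrying C27, and ring A (C17–C22) with the C21 ketone next to the gem-dimethyl carbon C22. There are seven stereocentres (3S,5R,9S,10R,13S,17R,18R): C3, C5, C10 and C9 run around the left decalin and C13, C18 and C17 are contiguous on the right. In each half a quaternary, methyl-bearing ring-fusion carbon (C10, C18) stands next to the tertiary carbon that carries the bridge (C9, C13), with the bridge equatorial and cis to the angular methyl. The fragile groups are the exocyclic methylene, which acid moves into ring B, and the C14=C15 alkene; in addition C3 must end as an alcohol and C21 as a ketone although their surroundings are almost identical. The real difficulty is to join two hindered halves through a bridge that bears no functional group while C9 is controlled without help from any nearby stereocentre. The key step exploits the fact that in left ring B the adjacent carbons C9 and C10 lie between C5 and C8, and C8 is sp2 in the target. Ring B is therefore a latent cyclohexenone C5(=O)–C10(CH3)=C9 with C8 as a ketal, and the bridge bond C9–C11 and the ring A bond C1–C10 can be formed one after the other across that one double bond.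

## Logic of the disconnections

31 ⇒ 30. No skeletal bond is cut: the C21 carbonyl is traced to its cyclic ketal. C21 must stay inert while C3 is reduced and C8 is olefinated, and the gain is that two ring A oxygen functions in nearly identical surroundings become distinguishable. The forward step must release the ketone under acid weak enough to leave the C8=C26 alkene in place.

30 ⇒ 29. The C8=C26 double bond is cut to a C8 carbonyl. The exocyclic alkene is the most acid-sensitive group and is therefore made late; a C8 carbonyl also puts C9 under thermodynamic control, and the wanted equatorial bridge is the stable arrangement. The forward olefination has to work on an α-branched ketone in the presence of a free hydroxyl.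

29 ⇒ 28 ⇒ 27. Two changes of oxidation level and no C–C bond: the C8 carbonyl goes back to an acyclic ketal and the C3 carbinol to a ketone. This removes stereocentre C3 and leaves two ketals of different lability. Forward, hydride must reach C3 from the α face and the hydrolysis must tell the two ketals apart.

27 ⇒ 25 (through 26). One C4–CH3 bond and the C5–H bond are cut, which returns the C3(=O)–C4=C5 enone. The quaternary C4 and the ring-fusion stereocentre C5 disappear together. Forward, a dissolving-metal reduction must protonate C5 on the α face and the regiodefined enolate must be alkylated on carbon.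

25 ⇒ 24. The C4=C5 bond is cut (retro-aldol condensation), which opens ring A to a 1,5-diketone. This exposes the pattern of a conjugate addition followed by a Michael addition. Forward, cyclisation must go through C4 onto C5 and end in the conjugated enone.

24 ⇒ 3 + 21 + 22 (through 23). The bonds C9–C11 and C1–C10 are cut. They flank what was the enone double bond of ring B, so one cut detaches the whole right half at the unfunctionalised bridge and the other detaches the ring A carbons. Three pieces of very different size result and the synthesis becomes convergent. Forward, C9 must be set by a chiral catalyst because 21 has no stereocentre near its reacting carbon, the second bond must form anti to the first, and both ketals must survive.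

3 ⇒ 2 ⇒ 1. The C6–C7 single bond is traced to an alkene and the ring to an arene whose para-methoxy carbon becomes the C8 ketal. This reaches a commercial phenol in two steps. Forward, only the less substituted alkene of the dienone may be reduced.

21 ⇒ 20 ⇒ 19 ⇒ 18. The C11–Mg bond goes back to C11–Br, C11–OH and a C11 ester. The skeleton is not simplified; the chain end is brought to the level that a sigmatropic rearrangement delivers. Forward, the ketal and the C14=C15 alkene must tolerate hydride, bromination and magnesium.

18 ⇒ 16 (through 17). The C12–C13 bond is cut by a retro-[3,3] shift, which moves the alkene to C13=C14 and places oxygen on C15. C13 must receive its carbon substituent on the more hindered β face, cis to the angular methyl, and an intramolecular suprafacial transfer from a 15β oxygen can do that. The stereocentre C13 is exchanged for a carbinol centre that a reduction can set. Forward, the rearrangement must proceed from a pseudo-equatorial oxygen.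

16 ⇒ 15 ⇒ 14 ⇒ 13 ⇒ 11 ⇒ 9 (through 12 and 10). The C15–O bond, then the C13–H bond (as an enol sulfonate) and the C14–C27 bond are cut. This leads back to a ketone at C13 that can enolise toward C14 only, so methylation, enol sulfonate formation and allylic oxidation are all regiochemically unambiguous. Forward, oxygen must enter at C15 and hydride must then attack C15 from the α face.

9 ⇒ 8 ⇒ 7 ⇒ 6 ⇒ 5 ⇒ 4. The C13 carbonyl is traced to an alcohol (a temporary mask), the C21 ketal to a ketone, the C17–H bond to a C16=C17 alkene, and the two C22–CH3 bonds are cut. This arrives at 4, which supplies C18 in the required absolute configuration and all ten ring carbons. Forward, the saturated carbonyl of 4 must be reduced selectively, both methyl groups must enter at C22 with deconjugation, and hydrogen must add to C17 anti to the angular methyl.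

## Other disconnections considered

Alternative 1: The cut goes through C17–C18 and C13–C14 of the right decalin, which opens its rings A and B at once and leads to trienone A1. In A1 an (E)-enone C12(=O)–C13=C18 and a 2-silyloxy diene C17=C16–C15=C14 are joined by the four-carbon tether C19–C22, and the left decalin is already attached at C11. Forward, heating A1 would bring about an intramolecular Diels–Alder reaction to give cycloadduct A2.
- In favour: two rings, two C–C bonds and the stereocentres C13, C17 and C18 (quaternary) would arise in one reagent-free, concerted step, and the exocyclic methylene of the left half should be untouched.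
- Against: the only control elements are the C21 ether on the tether and the distant left half, so neither the π-facial choice nor the endo/exo choice that decides the trans ring fusion is secured. A2 also carries a C12 ketone that must be removed, a C15 silyl enol ether where a C14=C15 alkene is needed, a C14 stereocentre that is destroyed again, and three different protecting groups.
- Comparison: in bonds and rings formed per step this plan is better than the chosen one. As a concerted thermal process it is at least its equal in functional-group tolerance. In stereocontrol it is weaker, because the chosen route takes C18 from enantiopure 4 and sets C13 by a suprafacial shift. In step economy it is not better: the adjustments after the cycloaddition would need about as many steps as the right half takes here, and the left half still has to be made in some other way before A1 can be assembled.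

Alternative 2: The cut is the C13–C18 bond, and right ring A is traced to an aromatic ring. This gives phenol A3, a 2,4-dimethylphenol with the allylsilane tether C16–C15(SiMe3)–C14(CH3)=C13 on C17 and the left half beyond C12. Forward, PhI(OAc)2 (trivalent iodine) would oxidise the phenol and the allylsilane would attack the para carbon C18 through C13 to give cyclohexa-2,5-dienone A4.
- In favour: a flat arene supplies the six carbons of ring A, C18 and C13 are formed together, the C14=C15 alkene with its methyl appears exactly where the target has it, and C21 emerges as a ketone without a protecting group. The last two points are an advantage over the chosen plan, which spends eight steps on the ring B pattern and carries a ketal at C21.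
- Against: the absolute configuration at C13 and C18 would have to come from an enantiopure silicon-bearing stereocentre at C15 (anti SE2′), which is a multi-step task of its own. The oxidant also meets the electron-rich exocyclic alkene of the left half, and capture of the oxidised phenol by solvent competes. A4 still needs saturation of C19=C20 and a reductive methylation of the C22=C17 enone to set C17 and the gem-dimethyl group.
- Comparison: structurally it is the equal of the chosen plan for the left half, which it does not address, and more direct for the right half. Mechanistically it rests on a cationic cyclisation whose facial control is less dependable than a ligand-controlled conjugate addition and a sigmatropic shift. In step count it could be a few steps shorter if A3 were easily accessible, so on step economy it is potentially the better plan, with the riskiest step placed late, when both halves are already joined.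

Alternative 3: The cut goes through C4–C5 and C9–C10, with the C3–O bond traced to an epoxide. The left decalin is opened to the (3S)-epoxy diene A5, which already carries the right half as its C21 ketal. Forward, Cp2TiCl (trivalent titanium, from Cp2TiCl2 and Mn) would open the epoxide to the C4 radical, two six-membered ring closures would form rings A and B, and the C8 radical would end as the exocyclic alkene. The product is the tetracyclic ketal A6, which is identical with 30.
- In favour: both left rings, the stereocentres C5, C9 and C10, the 3β-hydroxyl in its final oxidation state and the C8=C26 methylene would be made in one step, with no Wittig reaction and no ketal at C8. A5 could be assembled by alkylation chemistry from 20, so the right-half work of the chosen route would be kept and only step 23 would remain. On step economy this alternative is clearly better than the chosen plan (one step in place of steps 17–22), and on convergence it is its equal.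
- Against: radical polyene cyclisations of this kind commonly suffer from premature reduction and from endocyclic elimination. The relative configuration rests on a chair–chair fold with no adjustable control element. The C8 radical lies within reach of the C14=C15 alkene (closure of a six- or seven-membered ring), a competing path specific to this substrate. The configuration at C3 would have to be bought by an asymmetric dihydroxylation and epoxide formation on a polyene.
- Comparison: the chosen plan forms each bond by a polar, separately tunable event, sets C9 by a catalyst and sets C5 and C3 by well-understood substrate control. The alternative stakes four stereocentres on one radical cascade. The chosen plan is longer, but each of its steps can be corrected on its own.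

Key step: step 17

## Steps

Step 1
Reactants: 1 4-methoxy-2-methylphenol
Product: 2 4,4-dimethoxy-2-methylcyclohexa-2,5-dien-1-one
Conditions: PhI(OAc)2, MeOH, 0 °C
Reagents that add atoms: methanol, CO
Why: Oxidative dearomatisation of a para-alkoxyphenol by trivalent iodine; methanol attacks the para carbon, which already bears OMe, so the quinone monoketal (future C8 ketal) forms regiospecifically.

Step 2
Reactants: 2 4,4-dimethoxy-2-methylcyclohexa-2,5-dien-1-one
Product: 3 4,4-dimethoxy-2-methylcyclohex-2-en-1-one
Conditions: H2 (1 atm), RhCl(PPh3)3 (cat.), toluene, rt
Reagents that add atoms: none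
Why: Homogeneous hydrogenation with the monovalent rhodium complex discriminates by substitution: the disubstituted C6=C7 alkene is reduced and the methyl-bearing C9=C10 alkene is left; the neutral medium avoids loss of methanol and re-aromatisation.

Step 3
Reactants: 4 (S)-Wieland–Miescher ketone
Product: 5 (4aS,5S)-5-hydroxy-4a-methyl-4,4a,5,6,7,8-hexahydronaphthalen-2(3H)-one
Conditions: NaBH4 (0.3 equiv), EtOH, −10 °C
Reagents that add atoms: none
Why: Chemoselective carbonyl reduction: the saturated C13 ketone is more electrophilic than the vinylogous C21 ketone, and hydride enters anti to the angular methyl to give the 13β (equatorial) alcohol, which masks C13 for the next steps.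

Step 4
Reactants: 5 (4aS,5S)-5-hydroxy-4a-methyl-4,4a,5,6,7,8-hexahydronaphthalen-2(3H)-one
Product: 6 (4aS,5S)-5-hydroxy-1,1,4a-trimethyl-3,4,4a,5,6,7-hexahydronaphthalen-2(1H)-one
Conditions: KOtBu, MeI, t-BuOH, rt
Reagents that add atoms: iodomethane, CI
Why: Deconjugative α,α-dialkylation of the enone through its extended potassium dienolate puts both methyl groups on C22 and moves the alkene to C16=C17; the hindered neopentyl alkoxide is a far poorer nucleophile than the dienolate in tert-butanol.

Step 5
Reactants: 6 (4aS,5S)-5-hydroxy-1,1,4a-trimethyl-3,4,4a,5,6,7-hexahydronaphthalen-2(1H)-one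
Product: 7 (4aS,5S,8aR)-5-hydroxy-1,1,4a-trimethyloctahydronaphthalen-2(1H)-one
Conditions: H2 (4 atm), Pd/C, EtOH, rt
Reagents that add atoms: none
Why: Heterogeneous hydrogenation delivers hydrogen to C17 on the face opposite the angular C18 methyl, as with 4,4-dimethyl-5-ene steroids, and should give the trans-fused decalin (17α-H).

Step 6
Reactants: 7 (4aS,5S,8aR)-5-hydroxy-1,1,4a-trimethyloctahydronaphthalen-2(1H)-one
Product: 8 13β-hydroxy trans-decalin C21 ethylene ketal
Conditions: HOCH2CH2OH, p-TsOH (cat.), benzene, reflux (−H2O)
Reagents that add atoms: ethane-1,2-diol, OCCO
Why: Acid-catalysed ketalisation with azeotropic removal of water; C21 is the only carbonyl and the secondary alcohol is inert.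

Step 7
Reactants: 8 13β-hydroxy trans-decalin C21 ethylene ketal
Product: 9 trans-decalin 13-ketone C21 ethylene ketal
Conditions: (n-Pr4N)RuO4 (cat.), N-methylmorpholine N-oxide, 4 Å MS, CH2Cl2, rt
Reagents that add atoms: none
Why: Ley–Griffith oxidation of a secondary alcohol under neutral conditions, which leave the ketal untouched.

Step 8
Reactants: 9 trans-decalin 13-ketone C21 ethylene ketal
Product: 11 14-methyl 13-ketone C21 ethylene ketal, via lithium enolate 10 (not isolated)
Conditions: LiN(i-Pr)2, THF, −78 °C; MeI, −78 → 0 °C
Reagents that add atoms: iodomethane, CI
Why: Enolate alkylation: the ketone can enolise only toward C14 because C18 is quaternary, so C27 is installed regiospecifically; the configuration at C14 is of no consequence because C14 becomes sp2 in the next step.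

Step 9
Reactants: 11 14-methyl 13-ketone C21 ethylene ketal
Product: 13 C13 enol triflate (13-ene), via potassium enolate 12 (not isolated)
Conditions: KN(SiMe3)2, THF, −78 → 0 °C; PhNTf2, 0 °C
Reagents that add atoms: N-phenylbis(trifluoromethanesulfonimide), O=S(=O)(N(c1ccccc1)S(=O)(=O)C(F)(F)F)C(F)(F)F
Why: Enolisation is again possible toward C14 only, and O-sulfonylation of the potassium enolate by the triflimide gives the tetrasubstituted enol triflate.

Step 10
Reactants: 13 C13 enol triflate (13-ene)
Product: 14 14-methyl-13-ene C21 ethylene ketal
Conditions: Pd(OAc)2 (cat.), PPh3, n-Bu3N, HCO2H, DMF, 60 °C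
Reagents that add atoms: none
Why: Palladium-catalysed formate reduction of an enol triflate (oxidative addition to zerovalent palladium, formate exchange, loss of CO2, reductive elimination) replaces OTf by H without moving the alkene.

Step 11
Reactants: 14 14-methyl-13-ene C21 ethylene ketal
Product: 15 14-methyl-13-en-15-one C21 ethylene ketal
Conditions: CrO3, 3,5-dimethylpyrazole, CH2Cl2, −20 °C
Reagents that add atoms: chromium trioxide, O=[Cr](=O)=O
Why: Allylic oxidation with the CrO3–dimethylpyrazole complex (hexavalent chromium): C15 is the only allylic methylene, since C18 bears no hydrogen and the methyl group is oxidised much more slowly, so the 2-methyl enone should result.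

Step 12
Reactants: 15 14-methyl-13-en-15-one C21 ethylene ketal
Product: 16 15β-hydroxy-14-methyl-13-ene C21 ethylene ketal (15S)
Conditions: NaBH4, CeCl3·7H2O, MeOH, −40 → 0 °C
Reagents that add atoms: none
Why: Luche 1,2-reduction: axial delivery of hydride to C15 from the α face gives the pseudo-equatorial 15β alcohol, as with 5α-steroidal 1-en-3-ones.

Step 13
Reactants: 16 15β-hydroxy-14-methyl-13-ene C21 ethylene ketal (15S)
Product: 18 ethyl ester with CH2CO2Et on C13β and the C14=C15 alkene (13S), via mixed ketene acetal 17 (not isolated)
Conditions: MeC(OEt)3, EtCO2H (cat.), xylene, 140 °C (−EtOH)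
Reagents that add atoms: triethyl orthoacetate, CC(OCC)(OCC)OCC
Why: Johnson–Claisen rearrangement: the suprafacial [3,3] shift of the ketene acetal carries the two-carbon unit from the 15β oxygen to the β face of C13, cis to the angular methyl and equatorial, and leaves the alkene at C14=C15; the weak acid does not open the hindered ketal.

Step 14
Reactants: 18 ethyl ester with CH2CO2Et on C13β and the C14=C15 alkene (13S)
Product: 19 primary alcohol (C11–OH) of the right half
Conditions: LiAlH4, THF, 0 °C
Reagents that add atoms: none
Why: Hydride reduction of an ester to the primary alcohol; ketal and alkene are inert.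

Step 15
Reactants: 19 primary alcohol (C11–OH) of the right half
Product: 20 primary bromide (C11–Br) of the right half
Conditions: CBr4, PPh3, 2,6-lutidine, CH2Cl2, 0 °C
Reagents that add atoms: carbon tetrabromide, BrC(Br)(Br)Br
Why: Appel reaction (SN2 at an unhindered primary carbon); the base buffers traces of HBr and protects the ketal.

Step 16
Reactants: 20 primary bromide (C11–Br) of the right half
Product: 21 right-half C11 alkylmagnesium bromide (ether solution, titrated and used directly)
Conditions: Mg turnings, BrCH2CH2Br (cat.), Et2O, reflux
Reagents that add atoms: magnesium, [Mg]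
Why: Insertion of magnesium into a primary C–Br bond; the ketal and the trisubstituted alkene are compatible, and diethyl ether is the solvent that the copper-catalysed step needs.

Step 17
Reactants: 3 4,4-dimethoxy-2-methylcyclohex-2-en-1-one; 21 right-half C11 alkylmagnesium bromide; 22 pent-1-en-3-one
Product: 24 (9R,10R)-1,5-diketone carrying the right half, via bromomagnesium enolate 23 (not isolated)
Conditions: CuBr·SMe2 (5 mol %), (R)-1-[(SP)-2-(diphenylphosphino)ferrocenyl]ethyldicyclohexylphosphine (6 mol %), t-BuOMe, −78 °C, slow addition of 21 to 3 (1.3 equiv); then 22 (1.5 equiv), −78 → −40 °C; aq NH4Cl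
Reagents that add atoms: none
Why: The closest known reaction type is the conjugate addition of an alkylmagnesium bromide to a cyclic enone under a chiral copper bisphosphine catalyst, followed by Michael trapping of the magnesium enolate by a vinyl ketone. The monovalent copper complex is alkylated by 21 and binds the C9=C10 alkene of 3; oxidative addition gives a trivalent copper alkyl at C9, and reductive elimination forms C9–C11 and releases enolate 23 with its double bond fixed between C5 and C10. No ring is closed in this step. C9 (9R) is set by the ligand, which selects the Re face; the stereocentres of 21 are five bonds away, and since 21 is a single enantiomer any leakage shows up as a separable diastereomer. C10 (10R) is set by the substrate: the new C9 chain next to the C8 ketal shields one face of the tetrasubstituted enolate, so 22 is attacked at its terminal carbon anti to the chain, which forms C1–C10 trans to C11 and leaves the methyl cis to it. 1,4- over 1,2-addition is secured by slow addition of 21 at −78 °C to the preformed catalyst, and 23 cannot expel methoxide because the ketal carbon C8 is not adjacent to the enolate carbon. No Lewis acid is used for the trapping, since the acyclic C8 ketal would ionise; the magnesium counter-ion activates 22, and a small excess of 22 with an early quench limits oligomerisation.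

Step 18
Reactants: 24 (9R,10R)-1,5-diketone carrying the right half
Product: 25 ring A enone (C3 ketone, C4(CH3)=C5) with C8 dimethyl ketal
Conditions: KOH, MeOH, 60 °C
Reagents that add atoms: none
Why: Intramolecular aldol condensation (second stage of a Robinson annulation): the C4 enolate of the ethyl ketone adds to the C5 carbonyl to close the six-membered ring A, and loss of water gives the conjugated enone; both ketals are stable to base.

Step 19
Reactants: 25 ring A enone (C3 ketone, C4(CH3)=C5) with C8 dimethyl ketal
Product: 27 4,4-dimethyl 3-ketone (5α-H) with C8 dimethyl ketal, via lithium enolate 26 (not isolated)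
Conditions: Li, NH3 (l), THF, t-BuOH (1 equiv), −78 °C; MeI, −78 → −33 °C
Reagents that add atoms: iodomethane, CI
Why: Reductive alkylation of an enone: two-electron reduction with axial protonation of C5 on the α face gives the trans-fused C3–C4 enolate (5R), and C-methylation at C4 completes the gem-dimethyl group; the isolated C14=C15 alkene and the ketals are not reduced.

Step 20
Reactants: 27 4,4-dimethyl 3-ketone (5α-H) with C8 dimethyl ketal
Product: 28 3β-alcohol with C8 dimethyl ketal and C21 ethylene ketal
Conditions: NaBH4, MeOH–THF, 0 °C
Reagents that add atoms: none
Why: Hydride attacks C3 axially from the α face, because the β face is screened by the axial 4β- and 10β-methyl groups, and gives the equatorial 3β alcohol (3S).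

Step 21
Reactants: 28 3β-alcohol with C8 dimethyl ketal and C21 ethylene ketal
Product: 29 3β-hydroxy 8-ketone with C21 ethylene ketal
Conditions: PPTS (cat.), acetone–H2O, rt
Reagents that add atoms: water, O
Why: Selective ketal hydrolysis: an acyclic dimethyl ketal is cleaved far faster than the neopentyl dioxolane at C21; C9, now α to a ketone, keeps its equatorial bridge, which is the thermodynamic arrangement.

Step 22
Reactants: 29 3β-hydroxy 8-ketone with C21 ethylene ketal
Product: 30 3β-hydroxyonocera-8(26),14-dien-21-one C21 ethylene ketal
Conditions: Ph3PCH3Br, KOtBu, THF, rt → 60 °C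
Reagents that add atoms: methyltriphenylphosphonium bromide, C[P+](c1ccccc1)(c1ccccc1)c1ccccc1.[Br-]
Why: Wittig methylenation of the C8 ketone; excess ylide makes up for the alkoxide formed at C3, and any enolisation toward C9 is harmless because the natural configuration is the stable one.

Step 23
Reactants: 30 3β-hydroxyonocera-8(26),14-dien-21-one C21 ethylene ketal
Product: 31 3β-hydroxyonocera-8(26),14-dien-21-one (target)
Conditions: PPTS, acetone–H2O, 55 °C
Reagents that add atoms: water, O
Why: Acid-catalysed hydrolysis of the dioxolane with a weak acid, chosen so that the exocyclic C8=C26 alkene and the C14=C15 alkene do not migrate.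

## Compound list

1 | 4-methoxy-2-methylphenol | COc1ccc(O)c(C)c1 | starting material
2 | 4,4-dimethoxy-2-methylcyclohexa-2,5-dien-1-one | COC1(OC)C=CC(=O)C(C)=C1 | intermediate
3 | 4,4-dimethoxy-2-methylcyclohex-2-en-1-one (left ring B enone: C5 carbonyl, C10(CH3)=C9, C8 ketal) | COC1(OC)CCC(=O)C(C)=C1 | intermediate
4 | (S)-Wieland–Miescher ketone, (8aS)-8a-methyl-3,4,8,8a-tetrahydronaphthalene-1,6(2H,7H)-dione | O=C1CCCC2=CC(=O)CC[C@]12C | starting material
5 | (4aS,5S)-5-hydroxy-4a-methyl-4,4a,5,6,7,8-hexahydronaphthalen-2(3H)-one (13β-OH) | O[C@H]1CCCC2=CC(=O)CC[C@]12C | intermediate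
6 | (4aS,5S)-5-hydroxy-1,1,4a-trimethyl-3,4,4a,5,6,7-hexahydronaphthalen-2(1H)-one (13β-OH, C16=C17, C21 ketone) | O[C@H]1CCC=C2C(C)(C)C(=O)CC[C@]12C | intermediate
7 | (4aS,5S,8aR)-5-hydroxy-1,1,4a-trimethyloctahydronaphthalen-2(1H)-one (trans-decalin, 17α-H, 18β-CH3, 13β-OH) | O[C@H]1CCC[C@H]2C(C)(C)C(=O)CC[C@]12C | intermediate
8 | 13β-hydroxy trans-decalin C21 ethylene ketal | O[C@H]1CCC[C@H]2C(C)(C)C3(OCCO3)CC[C@]12C | intermediate
9 | trans-decalin 13-ketone C21 ethylene ketal | O=C1CCC[C@H]2C(C)(C)C3(OCCO3)CC[C@]12C | intermediate
10 | lithium C13–C14 enolate of 9 (not isolated) | [Li]OC1=CCC[C@H]2C(C)(C)C3(OCCO3)CC[C@]12C | intermediate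
11 | 14-methyl 13-ketone C21 ethylene ketal (14α-methyl epimer shown; the 14β epimer serves equally) | O=C1[C@H](C)CC[C@H]2C(C)(C)C3(OCCO3)CC[C@]12C | intermediate
12 | potassium enolate of 11 (not isolated) | [K]OC1=C(C)CC[C@H]2C(C)(C)C3(OCCO3)CC[C@]12C | intermediate
13 | C13 enol triflate: 13-(trifluoromethanesulfonyloxy)-14-methyl-13-ene C21 ethylene ketal | O=S(=O)(OC1=C(C)CC[C@H]2C(C)(C)C3(OCCO3)CC[C@]12C)C(F)(F)F | intermediate
14 | 14-methyl-13-ene C21 ethylene ketal (C13H=C14(CH3)) | C1=C(C)CC[C@H]2C(C)(C)C3(OCCO3)CC[C@]12C | intermediate
15 | 14-methyl-13-en-15-one C21 ethylene ketal | C1=C(C)C(=O)C[C@H]2C(C)(C)C3(OCCO3)CC[C@]12C | intermediate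
16 | 15β-hydroxy-14-methyl-13-ene C21 ethylene ketal (15S) | C1=C(C)[C@@H](O)C[C@H]2C(C)(C)C3(OCCO3)CC[C@]12C | intermediate
17 | mixed ketene acetal of 16, 15β-O–C(OEt)=CH2 (not isolated) | C1=C(C)[C@@H](OC(=C)OCC)C[C@H]2C(C)(C)C3(OCCO3)CC[C@]12C | intermediate
18 | ethyl ester: CH2CO2Et (C12, C11) on C13β, 13α-H, C14=C15, C21 ethylene ketal (13S,17R,18R) | CCOC(=O)C[C@H]1C(C)=CC[C@H]2C(C)(C)C3(OCCO3)CC[C@]12C | intermediate
19 | primary alcohol: CH2CH2OH on C13β, otherwise as 18 | OCC[C@H]1C(C)=CC[C@H]2C(C)(C)C3(OCCO3)CC[C@]12C | intermediate
20 | primary bromide: CH2CH2Br on C13β, otherwise as 18 | BrCC[C@H]1C(C)=CC[C@H]2C(C)(C)C3(OCCO3)CC[C@]12C | intermediate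
21 | right-half C11 alkylmagnesium bromide (C21 ethylene ketal) | Br[Mg]CC[C@H]1C(C)=CC[C@H]2C(C)(C)C3(OCCO3)CC[C@]12C | intermediate
22 | pent-1-en-3-one | C=CC(=O)CC | starting material
23 | bromomagnesium C5–C10 enolate of the C9 adduct (9R; not isolated) | Br[Mg]OC1=C(C)[C@@H](CC[C@H]2C(C)=CC[C@H]3C(C)(C)C4(OCCO4)CC[C@]23C)C(OC)(OC)CC1 | intermediate
24 | (9R,10R)-1,5-diketone: ring B ketone C5, C8 dimethyl ketal, C9 carrying the right half through C11–C12, C10 carrying CH3 and the 3-oxopentyl chain C1–C4 | O=C1CCC(OC)(OC)[C@H](CC[C@H]2C(C)=CC[C@H]3C(C)(C)C4(OCCO4)CC[C@]23C)[C@@]1(C)CCC(=O)CC | intermediate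
25 | ring A enone: C3 ketone, C4(CH3)=C5, C8 dimethyl ketal, C21 ethylene ketal | CC1=C2CCC(OC)(OC)[C@H](CC[C@H]3C(C)=CC[C@H]4C(C)(C)C5(OCCO5)CC[C@]34C)[C@@]2(C)CCC1=O | intermediate
26 | lithium C3–C4 enolate, 5α-H (not isolated) | COC1(OC)CC[C@H]2C(C)=C(O[Li])CC[C@]2(C)[C@H]1CC[C@H]1C(C)=CC[C@H]2C(C)(C)C3(OCCO3)CC[C@]12C | intermediate
27 | 4,4-dimethyl 3-ketone, 5α-H, C8 dimethyl ketal, C21 ethylene ketal | COC1(OC)CC[C@H]2C(C)(C)C(=O)CC[C@]2(C)[C@H]1CC[C@H]1C(C)=CC[C@H]2C(C)(C)C3(OCCO3)CC[C@]12C | intermediate
28 | 3β-alcohol, C8 dimethyl ketal, C21 ethylene ketal | COC1(OC)CC[C@H]2C(C)(C)[C@@H](O)CC[C@]2(C)[C@H]1CC[C@H]1C(C)=CC[C@H]2C(C)(C)C3(OCCO3)CC[C@]12C | intermediate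
29 | 3β-hydroxy 8-ketone, C21 ethylene ketal | O=C1CC[C@H]2C(C)(C)[C@@H](O)CC[C@]2(C)[C@H]1CC[C@H]1C(C)=CC[C@H]2C(C)(C)C3(OCCO3)CC[C@]12C | intermediate
30 | 3β-hydroxyonocera-8(26),14-dien-21-one C21 ethylene ketal | C=C1CC[C@H]2C(C)(C)[C@@H](O)CC[C@]2(C)[C@H]1CC[C@H]1C(C)=CC[C@H]2C(C)(C)C3(OCCO3)CC[C@]12C | intermediate
31 | 3β-hydroxyonocera-8(26),14-dien-21-one, (3S,5R,9S,10R,13S,17R,18R), CNP0110518.2 | C=C1CC[C@H]2C(C)(C)[C@@H](O)CC[C@]2(C)[C@H]1CC[C@H]1C(C)=CC[C@H]2C(C)(C)C(=O)CC[C@]12C | target

## Step count and least certain steps

Total step count: 23. Longest linear sequence: 21 steps (steps 3–23, from 4); steps 1–2 form the short branch to 3.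

Step 17 (key step). The most likely failure lies in the second bond: transfer of the vinyl ketone to the hindered, tetrasubstituted magnesium enolate has to compete with oligomerisation of 22 by the less hindered product enolate and with proton exchange. Incomplete facial control at C9 on this α-methyl, γ-ketal enone would add a second diastereomer. Fallback, setting out from 3 and 21 and returning at 25: the copper-catalysed addition is run as before, but the enolate is silylated (Me3SiCl, Et3N) and the trimethylsilyl enol ether F1 is isolated, at which stage a C9 epimer can be removed. MeLi in THF converts it into the lithium enolate F2, which is added to the α-silylated vinyl ketone 2-(trimethylsilyl)pent-1-en-3-one F3 (one step from (1-bromovinyl)trimethylsilane by way of its magnesium derivative and N-methoxy-N-methylpropanamide). The silyl group blocks polymerisation and stabilises the adduct, the α-silyl 1,5-diketone F4. KOH in methanol then removes silicon and closes ring A in one operation, so the route is rejoined at 25.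

Step 13 (Johnson–Claisen rearrangement). The oxygen on C15 is pseudo-equatorial, so the [3,3] shift has to pass through a boat-like ring B. If it is slow, acid-promoted ionisation of the allylic orthoester and elimination to a diene can take over. Fallback, from 16 to 19: a Mitsunobu reaction with picolinic acid (PPh3, diisopropyl azodicarboxylate) inverts C15 and gives the 15α-picolinate F5. CH2=CHMgBr with CuBr·SMe2 then effects a pyridine-directed anti SN2′ substitution that brings the vinyl group to the β face of C13 and moves the alkene to C14=C15, giving the 13β-vinyl compound F6. Hydroboration of the monosubstituted alkene with 9-BBN, followed by H2O2 and NaOH, gives 19.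

Step 11 (allylic oxidation). Oxygen may be introduced with allylic transposition, which would put the carbonyl at C13, or at the methyl group, and conversion of this hindered alkene may stay incomplete. Fallback, from 11 to 15, by carbonyl transposition in place of C–H oxidation: dehydrogenation with 2-iodoxybenzoic acid in DMSO at 70 °C gives the 14-methyl-14-en-13-one F7. H2O2 and NaOH in methanol give the 14α,15α-epoxy ketone F8. A Wharton reaction (N2H4·H2O, AcOH cat., MeOH) turns it into the 15α allylic alcohol F9, the C15 epimer of 16, which MnO2 oxidises to 15.

Step 19 (reductive methylation). Proton transfer to the enolate before or during alkylation would leave a 4-monomethyl ketone, and over-reduction at C3 or alkylation on oxygen are also possible on this large substrate. Fallback, from 25 to 27: the reduction is carried out as before, but the enolate is quenched with Me3SiCl and Et3N and the trimethylsilyl enol ether F10 is isolated. MeLi then regenerates the lithium enolate free of proton sources, and MeI in THF with a dipolar co-solvent gives 27.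

Step 23 (final deprotection). Hydrolysis of the hindered dioxolane may be slow enough for acid-promoted migration of the C8=C26 alkene into ring B to compete. Fallback, from 28 to 31, which avoids any acid once the alkene is present: aqueous HCl in THF removes both ketals of 28 and gives the 3β-hydroxy 8,21-diketone F11. Methylenation with a limited amount of Ph3P=CH2 (or with Zn, CH2Br2 and TiCl4) should then take place at C8 and not at C21, which is flanked by the quaternary C22, and gives 31 directly.

## Further compounds

F1 | step 17 | trimethylsilyl enol ether of the C9 adduct (C5–OSiMe3, C5=C10, 9R) | C[Si](C)(C)OC1=C(C)[C@@H](CC[C@H]2C(C)=CC[C@H]3C(C)(C)C4(OCCO4)CC[C@]23C)C(OC)(OC)CC1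
F2 | step 17 | lithium C5–C10 enolate of the C9 adduct | [Li]OC1=C(C)[C@@H](CC[C@H]2C(C)=CC[C@H]3C(C)(C)C4(OCCO4)CC[C@]23C)C(OC)(OC)CC1
F3 | step 17 | 2-(trimethylsilyl)pent-1-en-3-one | C=C(C(=O)CC)[Si](C)(C)C
F4 | step 17 | α-silyl 1,5-diketone (24 with SiMe3 on C2, both C2 epimers) | O=C1CCC(OC)(OC)[C@H](CC[C@H]2C(C)=CC[C@H]3C(C)(C)C4(OCCO4)CC[C@]23C)[C@@]1(C)CC(C(=O)CC)[Si](C)(C)C
F5 | step 13 | 15α-picolinate of the 14-methyl-13-ene C21 ethylene ketal | C1=C(C)[C@H](OC(=O)c3ccccn3)C[C@H]2C(C)(C)C3(OCCO3)CC[C@]12C
F6 | step 13 | 13β-vinyl-14-methyl-14-ene C21 ethylene ketal | C=C[C@H]1C(C)=CC[C@H]2C(C)(C)C3(OCCO3)CC[C@]12C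
F7 | step 11 | 14-methyl-14-en-13-one C21 ethylene ketal | O=C1C(C)=CC[C@H]2C(C)(C)C3(OCCO3)CC[C@]12C
F8 | step 11 | 14α,15α-epoxy-14-methyl 13-ketone C21 ethylene ketal | O=C1[C@]3(C)O[C@@H]3C[C@H]2C(C)(C)C4(OCCO4)CC[C@]12C
F9 | step 11 | 15α-hydroxy-14-methyl-13-ene C21 ethylene ketal | C1=C(C)[C@H](O)C[C@H]2C(C)(C)C3(OCCO3)CC[C@]12C
F10 | step 19 | trimethylsilyl enol ether (C3–OSiMe3, C3=C4, 5α-H) with C8 dimethyl ketal | COC1(OC)CC[C@H]2C(C)=C(O[Si](C)(C)C)CC[C@]2(C)[C@H]1CC[C@H]1C(C)=CC[C@H]2C(C)(C)C3(OCCO3)CC[C@]12C
F11 | step 23 | 3β-hydroxyonocer-14-ene-8,21-dione | O=C1CC[C@H]2C(C)(C)[C@@H](O)CC[C@]2(C)[C@H]1CC[C@H]1C(C)=CC[C@H]2C(C)(C)C(=O)CC[C@]12C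
A1 | alternative 1 | trienone: left decalin (3-OTBS) on C11, C12 ketone, (E)-C13=C18 enone, tether C19–C22 with 21-OPMB, (Z)-2-triethylsilyloxy diene C17=C16–C15=C14 | C=C1CC[C@H]2C(C)(C)[C@@H](O[Si](C)(C)C(C)(C)C)CC[C@]2(C)[C@H]1CC(=O)/C=C(\C)CC[C@H](OCc1ccc(OC)cc1)C(C)(C)/C=C/C(O[Si](CC)(CC)CC)=C/C
A2 | alternative 1 | C12-keto right decalin as its C15 triethylsilyl enol ether | C=C1CC[C@H]2C(C)(C)[C@@H](O[Si](C)(C)C(C)(C)C)CC[C@]2(C)[C@H]1CC(=O)[C@H]1[C@@H](C)C(O[Si](CC)(CC)CC)=C[C@H]2C(C)(C)[C@@H](OCc3ccc(OC)cc3)CC[C@]12C
A3 | alternative 2 | 2,4-dimethyl-3-substituted phenol with (E)-allylsilane tether (15R) and the left decalin (3-OTBS) | C=C1CC[C@H]2C(C)(C)[C@@H](O[Si](C)(C)C(C)(C)C)CC[C@]2(C)[C@H]1CC/C=C(\C)[C@@H](Cc1c(C)ccc(O)c1C)[Si](C)(C)C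
A4 | alternative 2 | right-half cross-conjugated dienone carrying the left half | C=C1CC[C@H]2C(C)(C)[C@@H](O[Si](C)(C)C(C)(C)C)CC[C@]2(C)[C@H]1CC[C@H]1C(C)=CCC2=C(C)C(=O)C=C[C@]12C
A5 | alternative 3 | (3S)-3,4-epoxy (5E,8E)-diene carrying the right half as C21 ethylene ketal | CC1(C)O[C@H]1CC/C(C)=C/CC/C(C)=C/CC[C@H]1C(C)=CC[C@H]2C(C)(C)C3(OCCO3)CC[C@]12C
A6 | alternative 3 | C21 ethylene ketal of the target (identical with 30) | C=C1CC[C@H]2C(C)(C)[C@@H](O)CC[C@]2(C)[C@H]1CC[C@H]1C(C)=CC[C@H]2C(C)(C)C3(OCCO3)CC[C@]12C
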